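The flasks differ in temperature.

| flask | substrate | coupling partner | temperature | time |
|---|---|---|---|---|
| Sunday's | 0.18 M | 2.00 equiv | −20 °C | 3.0 min |
| Monday's | 0.18 M | 2.00 equiv | 10 °C | 3.0 min |
| Saturday's | 0.18 M | 2.00 equiv | 25 °C | 3.0 min |
| Thursday's | 0.18 M | 2.00 equiv | −5 °C | 3.0 min |

    2 substrate ⇌ resting dimer, settled at all times (K1 = 11 /M, ΔH1 = −30.0 kJ/mol)
    substrate + coupling partner ⇌ product (K2 = 1.0 /M, k2 = 7.6 /M/s, Ea2 = 57.0 kJ/mol, ΔH2 = −14.0 kJ/mol)
    (constants at 25 °C)

- percentages count the substrate that a species holds: one resting dimer counts as two
- a step written with two of one species runs at k times the square of its concentration and takes two of it each time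
- the constants hold at 25 °C; other temperatures follow from the activation energies and enthalpies

1. which flask leads in amount of product, in percent of the substrate charged ("all alike" within 1.5 percentage points) (Sunday's / Monday's / Saturday's / Thursday's / all alike)
2. how much product is there at the end, in percent of the substrate charged: Sunday's
3. how much product is there at the end, in percent of the substrate charged: Monday's
4. how much product is there at the end, in percent of the substrate charged: Saturday's
5. how much product is there at the end, in percent of the substrate charged: Thursday's

I count in fractions of the charge: a is free substrate, d the share in the resting dimer (the resting state), y the share in product, and b the coupling partner left of its own charge. Sunday's is the coldest flask, and its step 2 runs slower than Saturday's by the factor 60. Its reverse half-life is still 0.247 min, short against 3.0 min, so I reckon from balance, which is thermodynamic control.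

At balance d = H times a squared, y = G b a, and a, d and y add up to one. For Sunday's, K1 grows to 94.5 /M, following 2.73 /M of step 2 by the power of the enthalpy ratio. So Sunday's hold H is 34.0 and its G is 0.982. With b at one, Sunday's y comes to 14.2%. That leaves Sunday's b at 92.9%, and its y falls to 13.3%.

For Saturday's, H is 3.96 and G is 0.360. Saturday's y is then 12.9%, then b of 93.5%, then y of 12.2%.

Removing a gives y = w b times the root of d. Here w is the dimer pull, the product share per root of dimer share with the partner at full charge, G over the root of H: 0.168 on Sunday's, 0.181 on Saturday's. My two end flasks differ by 1.1 percentage points, less than 1.5 points, so I say all alike. I did not reckon the other two.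

The forecast gives 13.3%, 12.7%, 12.2% and 13.1% for Sunday's, Monday's, Saturday's and Thursday's, and all alike: “Cooling favours the product but also locks more substrate into the dimer”.

The flasks give 13.3%, 12.8%, 12.2% and 13.1% in that order, so all alike.

From Sunday's to Saturday's the pull rises by the factor 1.07, while the root of the dimer share falls from 0.849 to 0.719. The neighbour is Sunday's flask with 5.00 equiv of coupling partner. Its pull is 0.421, and its hold is unchanged, so G is 2.46. The neighbour's balance gives y of 31.4%, then b of 93.7%, then y of 29.8%. That neighbour flask holds 29.9% product, 13.0% free substrate and 57.1% in the resting dimer.

The constants belong to no real substance.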